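The quinone ring (C1–C6; C1=O between C2–OMe and C6–hexaprenyl, C4=O between C3–H and C5–H) is cut into a squarate-derived four-carbon unit (C1, C2, C3, C4, joined by a temporary C1–C4 bond that the target lacks) and a two-carbon alkene (C6 bearing the chain, C5 as =CH2). In one operation, thermolysis of the 4-alkenyl-4-hydroxy-3-methoxycyclobutenone 20 releases ring strain by 4π opening, closes C4–C5 by 6π-electrocyclisation, aromatises, and is oxidised in the flask to the quinone. The step exploits the vinylogous ester O=C4–C3=C2–OMe, which fixes which squarate carbonyl accepts the side-chain alkenyllithium. The all-E chain comes from geranylgeraniol by two Zr-catalysed carboaluminations.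

Key step: step 9

Assumption: the target has no stereocentre, so "single enantiomer" reduces to the single all-E geometric isomer; the five E trisubstituted alkenes are the only stereo-elements to control. Ring numbering used throughout is that of the target (C1 = carbonyl between C2 and C6).

Step 1
Reactants: 1 (2E,6E,10E)-geranylgeraniol
Product: 2 (2E,6E,10E)-geranylgeranyl bromide
Conditions: PBr3 (0.4 equiv), Et2O, −10 °C
Reagents that add atoms: phosphorus tribromide, BrP(Br)Br
Why: The primary allylic alcohol is converted through its phosphite ester into the bromide by SN2 displacement (alcohol-to-bromide substitution) at low temperature, which should leave the 2E alkene and the chain untouched.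

Step 2
Reactants: 2 (2E,6E,10E)-geranylgeranyl bromide; 3 1-(trimethylsilyl)propyne
Product: 6 (5E,9E,13E)-6,10,14,18-tetramethylnonadeca-5,9,13,17-tetraen-1-yne, via lithiated silylpropyne 4 (not isolated), via silyl-capped tetraenyne 5 (not isolated)
Conditions: 3, n-BuLi, THF, −78 → −20 °C; then 2, −78 °C → rt; then MeOH, K2CO3, rt
Reagents that add atoms: none
Why: Deprotonated 1-(trimethylsilyl)propyne reacts at its CH2 terminus (the silyl group blocks the alkyne end) in an SN2 propargylation of the primary allylic bromide with retention of all E alkenes, and methanolic carbonate then cleaves the alkynyl C–Si bond (protodesilylation).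

Step 3
Reactants: 6 (5E,9E,13E)-6,10,14,18-tetramethylnonadeca-5,9,13,17-tetraen-1-yne
Product: 8 (1E,5E,9E,13E)-1-iodo-2,6,10,14,18-pentamethylnonadeca-1,5,9,13,17-pentaene, via alkenyldimethylalane 7 (not isolated)
Conditions: Me3Al (2 equiv), Cp2ZrCl2 (0.25 equiv), (CH2Cl)2, rt; then I2, THF, −30 → 0 °C
Reagents that add atoms: trimethylaluminium, C[Al](C)C; iodine, II
Why: Negishi Zr-catalysed methylalumination adds Me and Al syn across the terminal alkyne with Al at the terminus, so the new trisubstituted alkene is E, and iodinolysis of the C–Al bond proceeds with retention; the trisubstituted chain alkenes are inert.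

Step 4
Reactants: 8 (1E,5E,9E,13E)-1-iodo-2,6,10,14,18-pentamethylnonadeca-1,5,9,13,17-pentaene; 9 (4-bromobut-1-yn-1-yl)trimethylsilane
Product: 11 trimethyl[(5E,9E,13E,17E)-6,10,14,18,22-pentamethyltricosa-5,9,13,17,21-pentaen-1-yn-1-yl]silane, via homopropargylzinc bromide 10 (not isolated)
Conditions: 9, Zn dust, LiCl, THF, 50 °C; then 8, PdCl2(dppf) (5 mol %), THF, rt
Reagents that add atoms: none
Why: Negishi alkyl–alkenyl cross-coupling, in which Pd(0) inserts into the alkenyl C–I bond with retention, the primary alkylzinc transmetalates and reductive elimination forms the CH2–CH= bond of the next 1,5-diene link; the silyl group masks the alkyne.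

Step 5
Reactants: 11 trimethyl[(5E,9E,13E,17E)-6,10,14,18,22-pentamethyltricosa-5,9,13,17,21-pentaen-1-yn-1-yl]silane
Product: 12 (5E,9E,13E,17E)-6,10,14,18,22-pentamethyltricosa-5,9,13,17,21-pentaen-1-yne
Conditions: K2CO3, MeOH/THF, rt
Reagents that add atoms: none
Why: Base-catalysed methanolysis of the alkynyl C–Si bond (protodesilylation) frees the terminal alkyne without touching the alkenes.

Step 6
Reactants: 12 (5E,9E,13E,17E)-6,10,14,18,22-pentamethyltricosa-5,9,13,17,21-pentaen-1-yne; 13 2,3-dibromopropene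
Product: 15 (4E,8E,12E,16E,20E)-2-bromo-5,9,13,17,21,25-hexamethylhexacosa-1,4,8,12,16,20,24-heptaene, via alkenyldimethylalane 14 (not isolated)
Conditions: Me3Al, Cp2ZrCl2, (CH2Cl)2, rt; volatiles removed; then 13 (3 equiv), Pd(PPh3)4 (5 mol %), THF, 0 °C → rt
Reagents that add atoms: trimethylaluminium, C[Al](C)C
Why: A second Negishi carboalumination sets the last E trisubstituted alkene by syn addition, and Pd(0)-catalysed allylation of the alkenylalane (Negishi 1,4-diene synthesis) should occur at the allylic C–Br of 13 through the π-allyl complex, far faster than insertion into either 2-bromoalkene, with retention at the alkenyl carbon.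

Step 7
Reactants: 16 dimethyl squarate
Product: 18 methyl semisquarate (3-methoxycyclobut-3-ene-1,2-dione), via hydroxycyclobutenone 17 (not isolated)
Conditions: LiAlH(O-t-Bu)3 (1.05 equiv), THF, −78 → 0 °C; then cat. conc. HCl, CH2Cl2, rt
Reagents that add atoms: none
Why: One hydride adds 1,2 to a squarate carbonyl (the resulting vinylogous ester resists further reduction), and acid then ionises the carbinol with allylic transposition through the methoxy-stabilised oxocarbenium ion and loss of methanol (1,2-reduction followed by acid-catalysed elimination).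

Step 8
Reactants: 15 (4E,8E,12E,16E,20E)-2-bromo-5,9,13,17,21,25-hexamethylhexacosa-1,4,8,12,16,20,24-heptaene; 18 methyl semisquarate
Product: 20 (±)-4-hydroxy-3-methoxy-4-[(4E,8E,12E,16E,20E)-5,9,13,17,21,25-hexamethylhexacosa-1,4,8,12,16,20,24-heptaen-2-yl]cyclobut-2-en-1-one, via alkenyllithium 19 (not isolated)
Conditions: 15, t-BuLi (2.1 equiv), Et2O, −78 °C; then 18, THF, −78 °C; sat. NH4Cl, −78 °C
Reagents that add atoms: none
Why: Bromine–lithium exchange gives the alkenyllithium, which should add 1,2 at −78 °C to the more electrophilic cross-conjugated carbonyl of 18 (the one bonded to C–OMe, future C1) rather than to the vinylogous-ester carbonyl bonded to CH (organolithium addition to an alkoxycyclobutenedione), giving the racemic tertiary alcohol whose stereocentre is erased in step 9.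

Step 9
Reactants: 20 (±)-4-hydroxy-3-methoxy-4-[(4E,8E,12E,16E,20E)-5,9,13,17,21,25-hexamethylhexacosa-1,4,8,12,16,20,24-heptaen-2-yl]cyclobut-2-en-1-one
Product: 24 2-methoxy-6-[(2E,6E,10E,14E,18E)-3,7,11,15,19,23-hexamethyltetracosa-2,6,10,14,18,22-hexaen-1-yl]cyclohexa-2,5-diene-1,4-dione (target), via dienylketene 21 (not isolated), via cyclohexadienone 22 (not isolated), via hydroquinone 23 (not isolated)
Conditions: PhMe (0.01 M, degassed), 110 °C; then Ag2O, Na2SO4, rt
Reagents that add atoms: none
Why: Heating opens the strained cyclobutenone by conrotatory 4π electrocyclic cleavage of the C1–C4 bond (the bond the target lacks), the donor hydroxyl rotating outward so that the alkenyl group turns inward and the (Z)-dienylketene 21 results. Ketene carbon C4 and the alkene terminus C5 then join in a thermal disrotatory 6π-electrocyclisation (the six-membered ring is closed by a pericyclic C–C bond formation, not a polar exo/endo closure) to dienone 22, which enolises to the aromatic hydroquinone 23; Ag2O then removes two hydrogens in the same flask so that the air-sensitive hydroquinone is never handled. The closest known reaction type is the Moore-type thermal ring expansion of 4-alkenyl-4-hydroxycyclobutenones to hydroquinones and quinones. No stereocentre is formed, the carbinol centre of 20 is erased, and the E alkenes of the chain take no part. The step needs torquoselectivity (hydroxyl out, alkenyl in) and 6π closure in preference to capture of the ketene by the hydroxyl; the first is secured by the outward preference of the oxygen donor on the carbinol carbon and the second by the inward, s-cis-disposed 1,1-disubstituted vinyl group. The substitution pattern (C1=O flanked by C2–OMe and C6–chain) is already fixed by the site of addition in step 8.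

Compound list
1 | (2E,6E,10E)-geranylgeraniol | OC/C=C(\C)CC/C=C(\C)CC/C=C(\C)CCC=C(C)C | starting material
2 | (2E,6E,10E)-geranylgeranyl bromide | BrC/C=C(\C)CC/C=C(\C)CC/C=C(\C)CCC=C(C)C | intermediate
3 | 1-(trimethylsilyl)propyne | CC#C[Si](C)(C)C | starting material
4 | [3-(trimethylsilyl)prop-2-yn-1-yl]lithium | [Li]CC#C[Si](C)(C)C | intermediate
5 | trimethyl[(5E,9E,13E)-6,10,14,18-tetramethylnonadeca-5,9,13,17-tetraen-1-yn-1-yl]silane | C[Si](C)(C)C#CCC/C=C(\C)CC/C=C(\C)CC/C=C(\C)CCC=C(C)C | intermediate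
6 | (5E,9E,13E)-6,10,14,18-tetramethylnonadeca-5,9,13,17-tetraen-1-yne | C#CCC/C=C(\C)CC/C=C(\C)CC/C=C(\C)CCC=C(C)C | intermediate
7 | dimethyl[(1E,5E,9E,13E)-2,6,10,14,18-pentamethylnonadeca-1,5,9,13,17-pentaen-1-yl]alane | C[Al](C)/C=C(\C)CC/C=C(\C)CC/C=C(\C)CC/C=C(\C)CCC=C(C)C | intermediate
8 | (1E,5E,9E,13E)-1-iodo-2,6,10,14,18-pentamethylnonadeca-1,5,9,13,17-pentaene | I/C=C(\C)CC/C=C(\C)CC/C=C(\C)CC/C=C(\C)CCC=C(C)C | intermediate
9 | (4-bromobut-1-yn-1-yl)trimethylsilane | C[Si](C)(C)C#CCCBr | starting material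
10 | [4-(trimethylsilyl)but-3-yn-1-yl]zinc bromide | C[Si](C)(C)C#CCC[Zn]Br | intermediate
11 | trimethyl[(5E,9E,13E,17E)-6,10,14,18,22-pentamethyltricosa-5,9,13,17,21-pentaen-1-yn-1-yl]silane | C[Si](C)(C)C#CCC/C=C(\C)CC/C=C(\C)CC/C=C(\C)CC/C=C(\C)CCC=C(C)C | intermediate
12 | (5E,9E,13E,17E)-6,10,14,18,22-pentamethyltricosa-5,9,13,17,21-pentaen-1-yne | C#CCC/C=C(\C)CC/C=C(\C)CC/C=C(\C)CC/C=C(\C)CCC=C(C)C | intermediate
13 | 2,3-dibromopropene | C=C(Br)CBr | starting material
14 | dimethyl[(1E,5E,9E,13E,17E)-2,6,10,14,18,22-hexamethyltricosa-1,5,9,13,17,21-hexaen-1-yl]alane | C[Al](C)/C=C(\C)CC/C=C(\C)CC/C=C(\C)CC/C=C(\C)CC/C=C(\C)CCC=C(C)C | intermediate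
15 | (4E,8E,12E,16E,20E)-2-bromo-5,9,13,17,21,25-hexamethylhexacosa-1,4,8,12,16,20,24-heptaene | C=C(Br)C/C=C(\C)CC/C=C(\C)CC/C=C(\C)CC/C=C(\C)CC/C=C(\C)CCC=C(C)C | intermediate
16 | dimethyl squarate (3,4-dimethoxycyclobut-3-ene-1,2-dione) | COC1=C(OC)C(=O)C1=O | starting material
17 | 4-hydroxy-2,3-dimethoxycyclobut-2-en-1-one (racemic) | COC1=C(OC)C(O)C1=O | intermediate
18 | methyl semisquarate (3-methoxycyclobut-3-ene-1,2-dione) | COC1=CC(=O)C1=O | intermediate
19 | [(4E,8E,12E,16E,20E)-5,9,13,17,21,25-hexamethylhexacosa-1,4,8,12,16,20,24-heptaen-2-yl]lithium | [Li]C(=C)C/C=C(\C)CC/C=C(\C)CC/C=C(\C)CC/C=C(\C)CC/C=C(\C)CCC=C(C)C | intermediate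
20 | (±)-4-hydroxy-3-methoxy-4-[(4E,8E,12E,16E,20E)-5,9,13,17,21,25-hexamethylhexacosa-1,4,8,12,16,20,24-heptaen-2-yl]cyclobut-2-en-1-one | COC1=CC(=O)C1(O)C(=C)C/C=C(\C)CC/C=C(\C)CC/C=C(\C)CC/C=C(\C)CC/C=C(\C)CCC=C(C)C | intermediate
21 | (Z)-4-hydroxy-3-methoxy-5-methylidene dienylketene bearing the hexaprenyl chain (ring-opened form of 20; ketenyl and alkenyl groups cis) | O=C=C/C(OC)=C(/O)C(=C)C/C=C(\C)CC/C=C(\C)CC/C=C(\C)CC/C=C(\C)CC/C=C(\C)CCC=C(C)C | intermediate
22 | 4-hydroxy-3-methoxy-5-(all-E-hexaprenyl)cyclohexa-2,4-dien-1-one | COC1=CC(=O)CC(C/C=C(\C)CC/C=C(\C)CC/C=C(\C)CC/C=C(\C)CC/C=C(\C)CCC=C(C)C)=C1O | intermediate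
23 | 2-methoxy-6-(all-E-hexaprenyl)benzene-1,4-diol | COc1cc(O)cc(C/C=C(\C)CC/C=C(\C)CC/C=C(\C)CC/C=C(\C)CC/C=C(\C)CCC=C(C)C)c1O | intermediate
24 | 2-methoxy-6-[(2E,6E,10E,14E,18E)-3,7,11,15,19,23-hexamethyltetracosa-2,6,10,14,18,22-hexaen-1-yl]cyclohexa-2,5-diene-1,4-dione | COC1=CC(=O)C=C(C/C=C(\C)CC/C=C(\C)CC/C=C(\C)CC/C=C(\C)CC/C=C(\C)CCC=C(C)C)C1=O | target

Total step count: 9. Longest linear sequence: 8 steps (steps 1–6, 8, 9); step 7 is a one-step side branch.

Steps most likely to fail

Step 9 (key step). The hydroxyl of the ring-opened ketene may add to the ketene carbon (butenolide formation), or the free tertiary alcohol may ionise and lose methanol before the ring opens, so that electrocyclisation is outrun. The fallback sets out from 20 and comes back at 24. The tertiary hydroxyl is capped as its methyl ether (MeI, Ag2O, K2CO3, MeCN) to give 3,4-dimethoxy-4-[(4E,8E,12E,16E,20E)-5,9,13,17,21,25-hexamethylhexacosa-1,4,8,12,16,20,24-heptaen-2-yl]cyclobut-2-en-1-one F9. Its thermolysis in toluene, now with no hydroxyl to trap the ketene, should give 3,4-dimethoxy-5-(all-E-hexaprenyl)phenol F10. Oxidative demethylation of this para-methoxyphenol with ceric ammonium nitrate (MeCN/H2O, 0 °C) should give 24.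

Step 8. The basic alkenyllithium may abstract a proton (its own doubly allylic CH2 or the ring CH of 18), or add in conjugate fashion or at the other carbonyl, and the acid-labile adduct may ionise on isolation. The fallback sets out from 15 and 18 and comes back at 24; it needs no organolithium, and the position of a leaving group fixes the regiochemistry.
- Bromide 15 is stannylated with hexabutylditin and Pd(PPh3)4 to tributyl[(4E,8E,12E,16E,20E)-5,9,13,17,21,25-hexamethylhexacosa-1,4,8,12,16,20,24-heptaen-2-yl]stannane F4.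
- Dione 18 is reduced with LiAlH(O-t-Bu)3 to 4-hydroxy-3-methoxycyclobut-2-en-1-one F5 and converted with PPh3/CCl4 (Appel reaction) into 4-chloro-3-methoxycyclobut-2-en-1-one F6.
- Stille coupling of F4 with F6 (Pd2dba3, tri-2-furylphosphine, dioxane, 50–100 °C) should give 3-methoxy-4-alkenylcyclobut-2-en-1-one F7. This should ring-open and electrocyclise in the flask to 3-methoxy-5-(all-E-hexaprenyl)phenol F8, so the ring is still formed from the four-membered precursor.
- Teuber oxidation of F8 with Fremy's salt at the free para position, which lies between the methoxy and the chain, should give 24.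

Step 6. Pd(0) may also couple the product 2-bromoalkene with further alkenylalane, or transfer methyl from aluminium, eroding the 2-bromo-1,4-diene. The fallback sets out from 12 and comes back at 15.
- Alane 14 is converted into its butyl ate complex (n-BuLi) and trapped with paraformaldehyde to give (2E,6E,10E,14E,18E)-hexaprenol F1.
- PBr3 gives hexaprenyl bromide F2.
- Cu(I)-catalysed SN2 coupling with ethynylmagnesium bromide gives (4E,8E,12E,16E,20E)-5,9,13,17,21,25-hexamethylhexacosa-4,8,12,16,20,24-hexaen-1-yne F3.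
- Bromoboration of the terminal alkyne with B-bromo-9-BBN followed by protonolysis with acetic acid should give 15.

Further compounds
F1 | step 6 | (2E,6E,10E,14E,18E)-3,7,11,15,19,23-hexamethyltetracosa-2,6,10,14,18,22-hexaen-1-ol (hexaprenol) | OC/C=C(\C)CC/C=C(\C)CC/C=C(\C)CC/C=C(\C)CC/C=C(\C)CCC=C(C)C
F2 | step 6 | (2E,6E,10E,14E,18E)-1-bromo-3,7,11,15,19,23-hexamethyltetracosa-2,6,10,14,18,22-hexaene (hexaprenyl bromide) | BrC/C=C(\C)CC/C=C(\C)CC/C=C(\C)CC/C=C(\C)CC/C=C(\C)CCC=C(C)C
F3 | step 6 | (4E,8E,12E,16E,20E)-5,9,13,17,21,25-hexamethylhexacosa-4,8,12,16,20,24-hexaen-1-yne | C#CC/C=C(\C)CC/C=C(\C)CC/C=C(\C)CC/C=C(\C)CC/C=C(\C)CCC=C(C)C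
F4 | step 8 | tributyl[(4E,8E,12E,16E,20E)-5,9,13,17,21,25-hexamethylhexacosa-1,4,8,12,16,20,24-heptaen-2-yl]stannane | CCCC[Sn](CCCC)(CCCC)C(=C)C/C=C(\C)CC/C=C(\C)CC/C=C(\C)CC/C=C(\C)CC/C=C(\C)CCC=C(C)C
F5 | step 8 | 4-hydroxy-3-methoxycyclobut-2-en-1-one | COC1=CC(=O)C1O
F6 | step 8 | 4-chloro-3-methoxycyclobut-2-en-1-one | COC1=CC(=O)C1Cl
F7 | step 8 | 3-methoxy-4-[(4E,8E,12E,16E,20E)-5,9,13,17,21,25-hexamethylhexacosa-1,4,8,12,16,20,24-heptaen-2-yl]cyclobut-2-en-1-one | COC1=CC(=O)C1C(=C)C/C=C(\C)CC/C=C(\C)CC/C=C(\C)CC/C=C(\C)CC/C=C(\C)CCC=C(C)C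
F8 | step 8 | 3-methoxy-5-(all-E-hexaprenyl)phenol | COc1cc(O)cc(C/C=C(\C)CC/C=C(\C)CC/C=C(\C)CC/C=C(\C)CC/C=C(\C)CCC=C(C)C)c1
F9 | step 9 | 3,4-dimethoxy-4-[(4E,8E,12E,16E,20E)-5,9,13,17,21,25-hexamethylhexacosa-1,4,8,12,16,20,24-heptaen-2-yl]cyclobut-2-en-1-one | COC1=CC(=O)C1(OC)C(=C)C/C=C(\C)CC/C=C(\C)CC/C=C(\C)CC/C=C(\C)CC/C=C(\C)CCC=C(C)C
F10 | step 9 | 3,4-dimethoxy-5-(all-E-hexaprenyl)phenol | COc1cc(O)cc(C/C=C(\C)CC/C=C(\C)CC/C=C(\C)CC/C=C(\C)CC/C=C(\C)CCC=C(C)C)c1OC
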